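## Structural features

The target is a 3-substituted phthalide: a benzene ring fused through C3a and C7a to a γ-lactone (C1 carbonyl, O2, C3), with methoxy groups on C5 and C7, the second of which flanks C7a. C3 is a benzylic, oxygen-bearing stereocentre of S configuration and carries a six-methylene tether that ends at C2' of a 1,6-dioxaspiro[4.4]nonane; ring A (O1', C2', C3', C4', C5') and ring B (C5', O6', C7', C8', C9') share the spiro carbon C5', and C7' bears a methyl group. C2', C5' and C7' (all S) form one stereochemical cluster, whereas C3 is isolated from it by the tether, so neither set can direct the other. The fragile parts are the spiroketal, which opens under protic acid and, as a five-five system without a strong anomeric preference, re-closes to both C5' configurations, and the lactone, which hydroxide opens and whose benzylic C3–H a strong base could remove. The real difficulty is twofold: a lone stereocentre at C3 has to be created with absolute control on an unfunctionalised chain while a 1,2,3,5-tetrasubstituted arene is assembled with the right regiochemistry, and C5' has to end in one configuration although no equilibrium holds it there. The key step exploits three facts together: C3a and C7a are neighbouring ring carbons that bear the carbinol carbon C3 and the carboxyl carbon C1, O2 links C3 to C1, and the C7 methoxy group sits beside C7a. This is the pattern left when a carbon nucleophile and an acyl electrophile add across the triple bond of a 3-alkoxy aryne, and the oxygen on C3 can bring C1 with it as a carbamoyl group.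

## Logic of the disconnections

22 back to 21. The lactone bond O2–C1 is cut and C1 is written as a diisopropylcarboxamide. A tertiary benzamide ortho to a benzylic hydroxyl is exactly what an oxygen-to-carbon carbamoyl transfer leaves behind, and it closes to the five-membered lactone by plain acyl substitution. The bicyclic core becomes an open arene with two ortho substituents. The forward ring closure has to run under acid weak enough not to scramble C5'.

21 back to 15 and 16. The two aryl–carbon bonds at the neighbouring ring carbons are cut together: C3–C3a and C7a–C1. This removes the arene as an unfunctionalised unit (16, through 18 and 19) and turns the C3 stereocentre into the prochiral O–CH2 group of 15, whose oxygen already carries the future C1. It is the largest simplification of the plan: two skeletal bonds and one stereocentre in one operation. The forward step demands enantioselective removal of one methylene proton (17), release of 19 within the temperature range that 17 tolerates, retention at carbon, attack at the aryne carbon remote from the flanking methoxy group, and fast acyl transfer in 20. To meet these demands 15 is used as a single C5' epimer, keeps the hindered diisopropylcarbamoyl group that resists the alkyllithium base, and the two organolithiums are made in separate flasks.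

15 back to 13 and 14. The carbamate O–C(=O) bond is cut, because the carbamoyl group is both the director of the deprotonation and the source of C1. The precursor becomes a plain primary alcohol. The forward step is only an acylation under basic conditions, which the spiroketal tolerates.

13 back to 11. The hydroxyl-bearing carbon is traced, through 12, to the internal carbon of a terminal C=C bond, so one carbon is added in the retrosynthetic sense. A terminal alkene survives the strongly basic steps that assemble the ketal and needs no protecting group. The forward cleavage must not oxidise the ether C–H bonds or expose the ketal to acid.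

11 back to 10. No skeletal bond is cut; the single C5' configuration is traced to the equilibrium mixture of both spiro epimers. This accepts that no element of the substrate can fix C5' and places the problem at the earliest, least valuable bicyclic intermediate. The forward step needs a separation of two non-polar epimers and a mild acid that re-equilibrates the unwanted one without touching C2', C7' or the alkene.

10 back to 5 and 6. Both ketal bonds, O1'–C5' and O6'–C5', are cut to uncover 9, its carbonyl is masked as 8, and the C8'–C9' bond is cut between the hydrazone α-carbon and the CH2 of 6. A ketone with a γ-hydroxyl on each side is the retron of epoxide opening by an aza-enolate (7), and 6 delivers C7' with its configuration. The bicycle becomes acyclic. The forward step needs metalation at the methyl group of 5 in the presence of its alkoxide and attack at the unsubstituted epoxide carbon.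

5 back to 2 and 3. The C3'–C4' bond is cut in the same way. C2' is thereby traced to the stereocentre of a terminal epoxide and the three-carbon linchpin to 3. The forward step needs clean mono-alkylation through 4.

2 back to 1. No skeletal bond is cut; the single enantiomer is traced to the racemate by kinetic resolution. 1 is a catalogue chemical and the resolution of terminal epoxides is dependable. The cost is the loss of half the material.

## Other disconnections considered

Alternative 1: The cut removes both ring bonds to oxygen on the C2' side, O6'–C5' and O1'–C2', with the phthalide already complete; the precursor is the open-chain hydroxy keto E-allylic alcohol A1. In the forward direction PdCl2(MeCN)2, a divalent palladium salt, would let the C7' hydroxyl close ring B as a hemiketal and the hemiketal hydroxyl displace the allylic hydroxyl in a syn SN2' manner to close ring A, giving the alkenyl spiroketal A2; hydrogenation would then give 22.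
- In its favour: C2' would be set by chirality transfer from an allylic carbinol, a centre that asymmetric ketone reduction sets reliably. Both rings would close in one neutral operation at the end, so the spiroketal would never meet acid afterwards. On that point, and on precedent for the key step (an established reaction type against an untested one), this plan is the better one.
- Against it: nothing obvious decides which hemiketal epimer cyclises, so C5' is likely to be no better controlled than in the chosen plan (the two are equal here). A1 needs three separately made carbinol centres and a ketone that must stay open until the end. The arene and C3 must be built first by other means.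
- Step economy: clearly longer, since the chosen route obtains the whole ketal skeleton in two alkylations.

Alternative 2: The benzene ring itself is cut at C3a–C7a (with formal addition of water), so the arene is traced to the dioxinone-masked triketo acid A3. Et3N would fold A3 so that the dioxinone α-carbon adds to the ketone next to the silyloxy carbon; dehydration and enolisation would give the acetonide-protected resorcylate A4, and desilylation, lactonisation on the acetonide ester and double O-methylation would finish 22.
- In its favour: the oxygenation pattern and the position of the C3 side chain are written into the chain, so no regiochemical question of the aryne kind arises; on this point it is the better plan. No organometallic reagent is needed late, and the lactone can be closed with fluoride or base, which is kinder to C5' than acid.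
- Against it: the C3 stereocentre must be made beforehand as an α-silyloxy acyl unit on the spiroketal chain. It then sits α to a ketone in a 1,3,5-tricarbonyl array under amine base, where enolisation threatens it. Assembling A3 and the finishing operations add length.
- Comparison: the chosen plan creates C3 and both aryl bonds in one step from a CH2 group and is shorter by several steps, but its key step is mechanistically less certain than this well-understood aldol aromatisation.

Alternative 3: The cut is the O6'–C5' bond, made after adding a hydroxyl at C4'; the precursor is the phthalide-bearing 2,3-dihydrofuran A5 with an endocyclic C4'–C5' enol ether and a free C7' hydroxyl. Dimethyldioxirane would epoxidise the enol ether anti to the C2' chain, and methanol-assisted attack of the C7' hydroxyl at C5' with inversion would close ring B to give the 4'-hydroxy spiroketal A6; thiocarbonylation and Barton–McCombie reduction would then give 22.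
- In its favour: it is the only plan in which C5' is set kinetically by the substrate, so no epimer has to be separated and recycled. On spiro stereocontrol it is plainly better than the chosen route.
- Against it: the enol ether must be prepared with C2' and the whole phthalide chain in place. The oxidant meets an electron-rich dimethoxyarene. Two extra steps delete an oxygen the target does not contain, and everything after the cyclisation must stay acid-free. The arene and C3 are again left to another method.
- Comparison: it trades the step economy of the chosen plan for certainty at one centre, a fair trade only if the epimer separation in the chosen route proves impractical.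

Key step: step 7

Remark: 1 and (+)-sparteine are taken as purchasable; the spiroketal is numbered C2' (chain), C5' (spiro), C7' (methyl) in every compound; with retention at the C–Li bond, (+)-sparteine leads to (S)-C3, and (S)-configured 2 and 6 map onto (S)-C2' and (S)-C7'.

## Route

Step 1
Reactants: 1 rac-2-(oct-7-en-1-yl)oxirane (1,2-epoxy-9-decene)
Product: 2 (S)-2-(oct-7-en-1-yl)oxirane
Conditions: (S,S)-(salen)Co(OAc) (0.5 mol %), H2O (0.55 equiv), THF, 0 °C to rt; distillation
Reagents that add atoms: none
Why: Hydrolytic kinetic resolution of a terminal epoxide; the trivalent cobalt complex of the salen ligand (N,N'-bis(3,5-di-tert-butylsalicylidene)cyclohexane-1,2-diamine dianion) in its (S,S) form, the antipode that hydrolyses (R)-configured alkyl oxiranes fastest, should leave (S)-2, which is distilled from the diol. The remote alkene is inert.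

Step 2
Reactants: 2 (S)-2-(oct-7-en-1-yl)oxirane; 3 acetone N,N-dimethylhydrazone
Product: 5 (5S)-2-(2,2-dimethylhydrazinylidene)tridec-12-en-5-ol, via lithium aza-enolate of acetone dimethylhydrazone 4 (not isolated)
Conditions: 3 (1.5 equiv), n-BuLi, THF, −78 to 0 °C; then 2, 0 °C to rt; aq NH4Cl
Reagents that add atoms: none
Why: Aza-enolate alkylation with an epoxide; 4 should open 2 at the unsubstituted carbon by SN2 attack, so the stereocentre of 2 is untouched and becomes C2'. An excess of volatile 3 suppresses double alkylation.

Step 3
Reactants: 5 (5S)-2-(2,2-dimethylhydrazinylidene)tridec-12-en-5-ol; 6 (S)-2-methyloxirane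
Product: 10 (2S,5RS,7S)-7-methyl-2-(oct-7-en-1-yl)-1,6-dioxaspiro[4.4]nonane as the mixture of both C5' epimers, via O,C-dilithiated hydroxy hydrazone 7 (not isolated), via dihydroxy hydrazone 8 (not isolated), via dihydroxy ketone 9 (not isolated)
Conditions: n-BuLi (2.2 equiv), THF, −78 to 0 °C; 6 (2 equiv), 0 °C to rt; then 2 M HCl, THF, rt; short SiO2 plug
Reagents that add atoms: none
Why: A second aza-enolate epoxide opening, at the less substituted α-carbon of the hydrazone and at the CH2 of 6, is followed by hydrazone hydrolysis and acid spiroketalisation of 9; C2' and C7' come unchanged from 2 and 6. C5' is set under thermodynamic control and a five-five spiroketal has little anomeric bias, so both C5' epimers should form in comparable amounts and 10 is taken on as this mixture.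

Step 4
Reactants: 10 (2S,5RS,7S)-7-methyl-2-(oct-7-en-1-yl)-1,6-dioxaspiro[4.4]nonane as the mixture of both C5' epimers
Product: 11 (2S,5S,7S)-7-methyl-2-(oct-7-en-1-yl)-1,6-dioxaspiro[4.4]nonane
Conditions: SiO2 chromatography (pentane/Et2O) or preparative HPLC; (5R) fraction: pyridinium p-toluenesulfonate (5 mol %), CH2Cl2, rt, then Et3N and re-chromatography; repeated two to three times
Reagents that add atoms: none
Why: Acid-catalysed spiroketal epimerisation combined with separation: protonation of a ring oxygen opens a C5'–O bond to an oxocarbenium ion that re-closes on either face, so each pass should convert a further part of the unwanted (5R) material into 11. C2' and C7' keep their configuration because their C–O bonds never break, and the alkene is inert to the pyridinium salt.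

Step 5
Reactants: 11 (2S,5S,7S)-7-methyl-2-(oct-7-en-1-yl)-1,6-dioxaspiro[4.4]nonane
Product: 13 7-[(2S,5S,7S)-7-methyl-1,6-dioxaspiro[4.4]nonan-2-yl]heptan-1-ol, via aldehyde 12 (not isolated)
Conditions: O3, NaHCO3, CH2Cl2/MeOH, −78 °C; then NaBH4, −78 °C to rt
Reagents that add atoms: ozone, [O-][O+]=O
Why: Criegee ozonolysis with hydride work-up removes the terminal carbon and gives the primary alcohol directly. The spiroketal has no C=C or acetal C–H bond, and the bicarbonate buffer keeps the medium from turning acidic, so C5' should not equilibrate.

Step 6
Reactants: 13 7-[(2S,5S,7S)-7-methyl-1,6-dioxaspiro[4.4]nonan-2-yl]heptan-1-ol; 14 N,N-di(propan-2-yl)carbamoyl chloride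
Product: 15 7-[(2S,5S,7S)-7-methyl-1,6-dioxaspiro[4.4]nonan-2-yl]heptyl N,N-di(propan-2-yl)carbamate
Conditions: 14 (1.3 equiv), Et3N, CH2Cl2, reflux
Reagents that add atoms: none
Why: O-Acylation of a primary alcohol by a carbamoyl chloride with an amine base that scavenges HCl, so the ketal never meets acid. The hindered diisopropylcarbamoyl group later resists nucleophilic attack by s-BuLi and chelates lithium.

Step 7
Reactants: 15 7-[(2S,5S,7S)-7-methyl-1,6-dioxaspiro[4.4]nonan-2-yl]heptyl N,N-di(propan-2-yl)carbamate; 16 1-fluoro-3,5-dimethoxybenzene
Product: 21 2-[(1S)-1-hydroxy-7-[(2S,5S,7S)-7-methyl-1,6-dioxaspiro[4.4]nonan-2-yl]heptyl]-4,6-dimethoxy-N,N-di(propan-2-yl)benzamide, via (R)-alpha-lithio carbamate sparteine complex 17 (not isolated), via 1-fluoro-2-lithio-3,5-dimethoxybenzene 18 (not isolated), via 3,5-dimethoxybenzyne 19 (not isolated), via ortho-lithiated benzylic carbamate 20 (not isolated)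
Conditions: 15, s-BuLi (1.25 equiv), (+)-sparteine (1.3 equiv), Et2O, −78 °C, 5 h; separately 16 (2 equiv), s-BuLi (1.9 equiv), Et2O/THF, −78 °C; combine at −78 °C, warm slowly to −40 °C, then 0 °C; aq NH4Cl
Reagents that add atoms: none
Why: Proposed new method: insertion of an aryne into the C–Li bond of a sparteine-complexed α-lithiated carbamate with ensuing carbamoyl shift has not been shown on this substrate class; the closest known reaction types are the addition of organolithiums to arynes with trapping of the new aryl anion and the anionic 1,4 oxygen-to-carbon carbamoyl shift (a homologous anionic Fries rearrangement) of ortho-lithiated benzyl carbamates. Mechanism: s-BuLi with (+)-sparteine removes the pro-R proton of 15 to give the chelated, configurationally stable 17, while separately prepared 18 persists at −78 °C and loses LiF on warming to release 19. 17 then adds across the strained triple bond (carbolithiation) to form C3–C3a and the aryllithium 20, whose carbanion lies four atoms from the carbamoyl carbon and attacks it through a five-membered cyclic tetrahedral intermediate that opens by C–O cleavage to the lithium alkoxide of 21, forming C7a–C1. No ring is closed in the product, the cyclic species being only a transient. The single new stereocentre, C3, is controlled by the ligand: (+)-sparteine defines the C–Li configuration and non-benzylic dipole-stabilised α-oxy organolithiums react with retention, which corresponds to (S)-C3. The step needs attack at the aryne carbon remote from the flanking methoxy group; that methoxy group secures it by stabilising the developing negative charge on the adjacent carbon (future C7a) inductively, as is general for 3-alkoxyarynes. It also needs 17 to outcompete 18 and residual s-BuLi for 19, which an excess of 16, slow warming and the higher nucleophilicity of the sp3 carbanion should favour. The spiroketal offers no acidic or electrophilic site to the bases used.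

Step 8
Reactants: 21 2-[(1S)-1-hydroxy-7-[(2S,5S,7S)-7-methyl-1,6-dioxaspiro[4.4]nonan-2-yl]heptyl]-4,6-dimethoxy-N,N-di(propan-2-yl)benzamide
Product: 22 (3S)-5,7-dimethoxy-3-{6-[(2S,5S,7S)-7-methyl-1,6-dioxaspiro[4.4]nonan-2-yl]hexyl}-2-benzofuran-1(3H)-one
Conditions: AcOH (2 equiv), toluene, 80 °C
Reagents that add atoms: none
Why: Acid-assisted lactonisation of an ortho-(hydroxyalkyl) tertiary benzamide (5-exo-trig acyl substitution); the amide carbonyl is twisted out of conjugation by its two ortho substituents and the benzylic hydroxyl is held against it, and protonated diisopropylamine leaves. The C3–O bond is not broken, so C3 keeps its configuration. A weak acid in a non-polar solvent should leave C5' alone.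

## Compound list

1 | rac-2-(oct-7-en-1-yl)oxirane (1,2-epoxy-9-decene) | C=CCCCCCCC1CO1 | starting material
2 | (S)-2-(oct-7-en-1-yl)oxirane | C=CCCCCCC[C@H]1CO1 | intermediate
3 | acetone N,N-dimethylhydrazone | CC(C)=NN(C)C | starting material
4 | lithium aza-enolate of acetone N,N-dimethylhydrazone | [Li]CC(C)=NN(C)C | intermediate (not isolated)
5 | (5S)-2-(2,2-dimethylhydrazinylidene)tridec-12-en-5-ol | C=CCCCCCC[C@H](O)CCC(C)=NN(C)C | intermediate
6 | (S)-2-methyloxirane ((S)-propylene oxide) | C[C@H]1CO1 | starting material
7 | O,C-dilithiated 5 (lithium alkoxide, lithiated at the hydrazone methyl group) | C=CCCCCCC[C@H](O[Li])CCC(C[Li])=NN(C)C | intermediate (not isolated)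
8 | (2S,8S)-5-(2,2-dimethylhydrazinylidene)hexadec-15-ene-2,8-diol | C=CCCCCCC[C@H](O)CCC(=NN(C)C)CC[C@H](C)O | intermediate (not isolated)
9 | (2S,8S)-2,8-dihydroxyhexadec-15-en-5-one | C=CCCCCCC[C@H](O)CCC(=O)CC[C@H](C)O | intermediate (not isolated)
10 | (2S,5RS,7S)-7-methyl-2-(oct-7-en-1-yl)-1,6-dioxaspiro[4.4]nonane, mixture of both C5' epimers | C=CCCCCCC[C@H]1CCC2(CC[C@H](C)O2)O1 | intermediate
11 | (2S,5S,7S)-7-methyl-2-(oct-7-en-1-yl)-1,6-dioxaspiro[4.4]nonane | C=CCCCCCC[C@H]1CC[C@]2(CC[C@H](C)O2)O1 | intermediate
12 | 7-[(2S,5S,7S)-7-methyl-1,6-dioxaspiro[4.4]nonan-2-yl]heptanal | O=CCCCCCC[C@H]1CC[C@]2(CC[C@H](C)O2)O1 | intermediate (not isolated)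
13 | 7-[(2S,5S,7S)-7-methyl-1,6-dioxaspiro[4.4]nonan-2-yl]heptan-1-ol | OCCCCCCC[C@H]1CC[C@]2(CC[C@H](C)O2)O1 | intermediate
14 | N,N-di(propan-2-yl)carbamoyl chloride | CC(C)N(C(C)C)C(=O)Cl | starting material
15 | 7-[(2S,5S,7S)-7-methyl-1,6-dioxaspiro[4.4]nonan-2-yl]heptyl N,N-di(propan-2-yl)carbamate | CC(C)N(C(C)C)C(=O)OCCCCCCC[C@H]1CC[C@]2(CC[C@H](C)O2)O1 | intermediate
16 | 1-fluoro-3,5-dimethoxybenzene | COc1cc(F)cc(OC)c1 | starting material
17 | (1R)-1-lithio-7-[(2S,5S,7S)-7-methyl-1,6-dioxaspiro[4.4]nonan-2-yl]heptyl N,N-di(propan-2-yl)carbamate, (+)-sparteine on lithium not drawn | [Li][C@H](CCCCCC[C@H]1CC[C@]2(CC[C@H](C)O2)O1)OC(=O)N(C(C)C)C(C)C | intermediate (not isolated)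
18 | 1-fluoro-2-lithio-3,5-dimethoxybenzene | COc1cc(F)c([Li])c(OC)c1 | intermediate (not isolated)
19 | 3,5-dimethoxybenzyne (1,2-didehydro-3,5-dimethoxybenzene) | COC1=CC(OC)=CC#C1 | intermediate (not isolated)
20 | (1S)-1-(2-lithio-3,5-dimethoxyphenyl)-7-[(2S,5S,7S)-7-methyl-1,6-dioxaspiro[4.4]nonan-2-yl]heptyl N,N-di(propan-2-yl)carbamate | COc1cc(OC)c([Li])c(c1)[C@H](CCCCCC[C@H]2CC[C@]3(CC[C@H](C)O3)O2)OC(=O)N(C(C)C)C(C)C | intermediate (not isolated)
21 | 2-[(1S)-1-hydroxy-7-[(2S,5S,7S)-7-methyl-1,6-dioxaspiro[4.4]nonan-2-yl]heptyl]-4,6-dimethoxy-N,N-di(propan-2-yl)benzamide | COc1cc(OC)c(C(=O)N(C(C)C)C(C)C)c(c1)[C@H](CCCCCC[C@H]2CC[C@]3(CC[C@H](C)O3)O2)O | intermediate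
22 | (3S)-5,7-dimethoxy-3-{6-[(2S,5S,7S)-7-methyl-1,6-dioxaspiro[4.4]nonan-2-yl]hexyl}-2-benzofuran-1(3H)-one | COc1cc(OC)c2c(c1)[C@H](CCCCCC[C@H]1CC[C@]3(CC[C@H](C)O3)O1)OC2=O | target

## Step count and least certain steps

Total step count: 8. Longest linear sequence: 8 steps (1 to 22); 3, 6, 14 and 16 are bought and enter directly.

Step 7 (key step, proposed new method). The most likely failures are processes of mismatch and competition:
- chemical decay or loss of configuration of the lithiated carbamate before fluoride elimination from the aryllithium sets in;
- capture of the aryne by its own aryllithium precursor or by residual s-BuLi;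
- metalation of 16 between the two methoxy groups, a position from which no fluoride can be lost;
- stalling of the acyl transfer.

Fallback (known chemistry only; sets out from 15, returns at 22): lithiation–borylation, bromination and carbonylative lactonisation. 15 would be deprotonated as in step 7 to 17 and trapped at −78 °C with commercial 2-(3,5-dimethoxyphenyl)-4,4,5,5-tetramethyl-1,3,2-dioxaborolane to give the lithium boronate complex F1 (retention at carbon). Warming, with MgBr2·OEt2 in MeOH if needed, would trigger the 1,2-aryl shift with expulsion of the carbamate (inversion at carbon) to give the secondary benzylic boronic ester F2. NaOH/H2O2 would give the benzylic alcohol F3 with retention. Retention, inversion and retention together give the same (S) sense at C3 as in 21 with the same (+)-sparteine. NBS in MeCN at 0 °C should brominate ortho to the side chain and para to a methoxy group to give the aryl bromide F4. Pd(OAc)2 with 1,1'-bis(diphenylphosphino)ferrocene under CO with Et3N (carbonylative lactonisation of an ortho-bromobenzyl alcohol) would close the lactone to 22.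

Step 3. What may go wrong is incomplete second metalation (proton return within the alkoxide aggregate), metalation at the already substituted α-carbon, or alkylation on oxygen in place of carbon. Fallback (sets out from 6 and 2, returns at 10): alkyne-diol cycloisomerisation in place of the hydrazone linchpin. 6 would be opened by lithiated 1-(trimethylsilyl)propyne to give (2S)-6-(trimethylsilyl)hex-5-yn-2-ol F5. K2CO3 in MeOH would remove silicon to give (2S)-hex-5-yn-2-ol F6. Its dilithio derivative with BF3·OEt2 would open 2 at the terminal carbon (Yamaguchi–Hirao alkynylation) to give (2S,8S)-hexadec-15-en-5-yne-2,8-diol F7. AuCl, a monovalent gold salt, in CH2Cl2/MeOH would add both hydroxyls to the same alkyne carbon and give 10. This replaces the two carbanion alkylations but not the thermodynamic setting of C5'.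

Step 4. What may go wrong is insufficient chromatographic resolution of two non-polar epimers that carry no chromophore, so that the recycling loop delivers enriched but not pure material. Fallback (sets out from 10, returns at 13): separation at a later, derivatised stage. The mixture 10 would be ozonised and reduced under the conditions of step 5 to give 7-[(2S,5RS,7S)-7-methyl-1,6-dioxaspiro[4.4]nonan-2-yl]heptan-1-ol as both C5' epimers F8. 4-Nitrobenzoyl chloride with pyridine would convert it into the UV-active esters, from which preparative HPLC or fractional crystallisation should give 7-[(2S,5S,7S)-7-methyl-1,6-dioxaspiro[4.4]nonan-2-yl]heptyl 4-nitrobenzoate F9; the (5R) ester would be re-equilibrated with pyridinium p-toluenesulfonate and separated again. K2CO3 in MeOH would cleave the ester of F9 to 13.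

Step 8. What may go wrong is sluggish acyl substitution at the doubly ortho-substituted diisopropylamide, which would push towards stronger acid and with it equilibration at C5'. Fallback (sets out from 21, returns at 22): a redox detour without protic acid. Cp2Zr(H)Cl in THF would reduce the tertiary amide to the aldehyde oxidation level, which closes onto the neighbouring hydroxyl as the lactol F10. Ag2CO3 on Celite in hot toluene would oxidise the lactol to 22.

Step 5. What may go wrong is oxidation of the ether C–H bonds beside the ring oxygens by excess ozone, or acid from peroxidic intermediates equilibrating C5'. Fallback (sets out from 11, returns at 13): dihydroxylation and glycol cleavage. OsO4 (catalytic) with N-methylmorpholine N-oxide would give the terminal diol F11, NaIO4 would cleave it to 12, and NaBH4 would reduce 12 to 13.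

## Further compounds

F1 | step 7 | lithium boronate complex from 17 and 2-(3,5-dimethoxyphenyl)-4,4,5,5-tetramethyl-1,3,2-dioxaborolane, (R) at the carbamate carbon | [Li+].COc1cc(OC)cc(c1)[B-]2(OC(C)(C)C(C)(C)O2)[C@H](CCCCCC[C@H]3CC[C@]4(CC[C@H](C)O4)O3)OC(=O)N(C(C)C)C(C)C
F2 | step 7 | 2-[(1S)-1-(3,5-dimethoxyphenyl)-7-[(2S,5S,7S)-7-methyl-1,6-dioxaspiro[4.4]nonan-2-yl]heptyl]-4,4,5,5-tetramethyl-1,3,2-dioxaborolane | COc1cc(OC)cc(c1)[C@H](CCCCCC[C@H]2CC[C@]3(CC[C@H](C)O3)O2)B4OC(C)(C)C(C)(C)O4
F3 | step 7 | (1S)-1-(3,5-dimethoxyphenyl)-7-[(2S,5S,7S)-7-methyl-1,6-dioxaspiro[4.4]nonan-2-yl]heptan-1-ol | COc1cc(OC)cc(c1)[C@H](CCCCCC[C@H]2CC[C@]3(CC[C@H](C)O3)O2)O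
F4 | step 7 | (1S)-1-(2-bromo-3,5-dimethoxyphenyl)-7-[(2S,5S,7S)-7-methyl-1,6-dioxaspiro[4.4]nonan-2-yl]heptan-1-ol | COc1cc(OC)c(Br)c(c1)[C@H](CCCCCC[C@H]2CC[C@]3(CC[C@H](C)O3)O2)O
F5 | step 3 | (2S)-6-(trimethylsilyl)hex-5-yn-2-ol | C[C@H](O)CCC#C[Si](C)(C)C
F6 | step 3 | (2S)-hex-5-yn-2-ol | C[C@H](O)CCC#C
F7 | step 3 | (2S,8S)-hexadec-15-en-5-yne-2,8-diol | C=CCCCCCC[C@H](O)CC#CCC[C@H](C)O
F8 | step 4 | 7-[(2S,5RS,7S)-7-methyl-1,6-dioxaspiro[4.4]nonan-2-yl]heptan-1-ol (both C5' epimers) | OCCCCCCC[C@H]1CCC2(CC[C@H](C)O2)O1
F9 | step 4 | 7-[(2S,5S,7S)-7-methyl-1,6-dioxaspiro[4.4]nonan-2-yl]heptyl 4-nitrobenzoate | O=C(OCCCCCCC[C@H]1CC[C@]2(CC[C@H](C)O2)O1)c1ccc(cc1)[N+](=O)[O-]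
F10 | step 8 | (3S)-5,7-dimethoxy-3-{6-[(2S,5S,7S)-7-methyl-1,6-dioxaspiro[4.4]nonan-2-yl]hexyl}-1,3-dihydro-2-benzofuran-1-ol (lactol, both C1 epimers) | COc1cc(OC)c2c(c1)[C@H](CCCCCC[C@H]1CC[C@]3(CC[C@H](C)O3)O1)OC2O
F11 | step 5 | 8-[(2S,5S,7S)-7-methyl-1,6-dioxaspiro[4.4]nonan-2-yl]octane-1,2-diol (both C2 epimers) | OCC(O)CCCCCC[C@H]1CC[C@]2(CC[C@H](C)O2)O1
A1 | alternative 1 | (3S)-3-[(5S,6E,13S)-5,13-dihydroxy-10-oxotetradec-6-en-1-yl]-5,7-dimethoxy-2-benzofuran-1(3H)-one (hydroxy keto E-allylic alcohol) | COc1cc(OC)c2c(c1)[C@H](CCCC[C@H](O)/C=C/CCC(=O)CC[C@H](C)O)OC2=O
A2 | alternative 1 | spiroketal phthalide with an E-alkene between the two chain carbons next to C2' | COc1cc(OC)c2c(c1)[C@H](CCCC/C=C/[C@H]1CC[C@]3(CC[C@H](C)O3)O1)OC2=O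
A3 | alternative 2 | 2,2-dimethyl-6-(2,4-dioxoalkyl)-1,3-dioxin-4-one with the (S)-tert-butyldimethylsilyloxy carbon and the spiroketal chain | CC1(C)OC(=O)C=C(O1)CC(=O)CC(=O)[C@@H](O[Si](C)(C)C(C)(C)C)CCCCCC[C@H]2CC[C@]3(CC[C@H](C)O3)O2
A4 | alternative 2 | 7-hydroxy-2,2-dimethyl-5-[(1S)-1-(tert-butyldimethylsilyloxy)alkyl]-1,3-benzodioxin-4-one with the spiroketal chain | CC1(C)OC(=O)c2c(O1)cc(O)cc2[C@H](CCCCCC[C@H]3CC[C@]4(CC[C@H](C)O4)O3)O[Si](C)(C)C(C)(C)C
A5 | alternative 3 | phthalide with a 2,3-dihydrofuran ring A (C4'–C5' enol ether) and a free (S)-C7' hydroxyl on the C5' side chain | COc1cc(OC)c2c(c1)[C@H](CCCCCC[C@H]1CC=C(CC[C@H](C)O)O1)OC2=O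
A6 | alternative 3 | 4'-hydroxy spiroketal phthalide with the target configuration at C2', C5' and C7' | COc1cc(OC)c2c(c1)[C@H](CCCCCC[C@H]1C[C@H](O)[C@]3(CC[C@H](C)O3)O1)OC2=O
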